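The numbers in the tables were computed for an exercise; the scatter is artificial.

The winter run levels off with first end groups near 14.9% of their charge, and the spring run, with more second end groups, near 5.97%. Your flask has fewer second end groups than either.

all flasks: first end groups 0.074 M
- winter: second end groups 0.10 M; run made earlier
- spring: second end groups 0.16 M; run made earlier
- flask: second end groups 0.0725 M; time 4.0 min

| run | time / min | links / % | first end groups / % |
|---|---|---|---|
| winter | 0.200 | 74.0 | 25.1 |
| winter | 0.333 | 80.9 | 18.7 |
| winter | 0.667 | 84.2 | 15.6 |
| winter | 1.33 | 81.5 | 15.9 |
| winter | 2.50 | 84.9 | 13.1 |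
| spring | 0.500 | 96.0 | 7.8 |
| spring | 1.00 | 91.9 | 6.0 |
| spring | 1.33 | 92.3 | 7.0 |
| spring | 2.00 | 91.1 | 5.5 |
| spring | 2.50 | 90.3 | 5.4 |

(each reading ± 1 percentage point)

- each molecule carries two end groups: a chain counts once for every two ends that are left, dead ends included; the units are half of the end groups of the two monomers charged
- steps that have been proposed: first end groups + second end groups <-> links; links -> over-reaction product
- a link that another step uses up counts as cut, two dead ends; so do two ends of one kind that react with each other

- average number of monomer units in a chain (unreacted monomers counted as chains of one) at 4.0 min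
- part of the first end groups that has reacted at 4.0 min

1. Follow one first end group. It is free, linked or over-reacted, and the odds between the first two are [links]/[first end groups]. Winter from 0.667 min on gives 5.62 at [second end groups] = 0.0370 M. Spring from 1.00 min on gives 15.3 at 0.0904 M.
2. Divide the odds by [second end groups]: winter reads 152 L mol⁻¹, spring 169 L mol⁻¹. Their mean, 161 L mol⁻¹, a reading that carries the scatter of both runs, is the link odds per unit of free [second end groups], the equilibrium constant.
3. Start of the curve: winter's first reading, with the way back ignored, gives a low forward constant of 1.84 L mol⁻¹ s⁻¹. So I expect your flask to start near 0.593 M min⁻¹, and, still ignoring the way back, links to pass [first end groups] near 0.122 min.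
4. Level: the charges differ by 0.00150 M, so [second end groups] = [first end groups] − d. Solving the quadratic with K, over-reaction product left aside, gives [first end groups] = 0.0192 M and [second end groups] = 0.0177 M, so my estimate is c = 74.0%.
5. Knee: the estimated relaxation time is 0.210 min, shorter than 4.0 min, so I expect your flask to reach that level well before the asked time.
6. Tail: the last balance gaps of both runs read 0.0142 min⁻¹, noisily. In your flask that makes an estimated 0.00312 M of over-reaction product, each one a cut, and I expect dp to sag from 3.96 to 3.39.
7. The forecast says dp 3.45 and c 74.8%, holding that “the flask is at quasi-equilibrium by 4 min”. Its c stands 0.80 percentage points above mine, and its dp stands 0.0600 above mine.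

    first end groups + second end groups ⇌ links (K = 160 L mol⁻¹, k = 2.20 L mol⁻¹ s⁻¹)
    links → over-reaction product (k = 2.10 × 10⁻⁴ s⁻¹)

The flask gives dp 3.53 and c 74.5%, so the forecast holds within its margins. The flask's dp had stood at 3.83 at 1.00 min, higher than at the asked time. Now take the neighbour flask, the same recipe with 0.018 M of first end groups. The same quadratic with K gives [first end groups] = 0.00179 M, so c = 90.1%. That neighbour flask gives c = 90.4%.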